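Start with a subtraction: the charge less the substrate left is what has reacted.

| flask | substrate | temperature | remark | time |
|---|---|---|---|---|
| red | 0.50 M | 24 °C | run made earlier |  |
| green | 2 M | 32 °C | run made earlier |  |
| alder | 1.0 M | 35 °C |  | 40 min |
| maple | 1.0 M | 20 °C |  | 120 min |

| run | time / min | product / % | substrate / % |
|---|---|---|---|
| red | 6.00 | 2.9 | 95.8 |
| red | 10.0 | 3.9 | 90.7 |
| red | 15.0 | 5.9 | 87.4 |
| red | 25.0 | 8.2 | 80.0 |
| red | 30.0 | 9.5 | 74.5 |
| red | 50.0 | 16.7 | 63.9 |
| red | 80.0 | 24.2 | 48.5 |
| green | 4.00 | 4.0 | 92.5 |
| green | 6.00 | 5.3 | 88.3 |
| green | 8.00 | 8.5 | 83.2 |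
| green | 15.0 | 13.7 | 67.8 |
| green | 20.0 | 17.0 | 60.5 |
| green | 30.0 | 23.1 | 47.5 |
| green | 50.0 | 34.7 | 27.7 |

(each reading ± 1 percentage point)

- which one finishes higher in amount of product, in percent of the substrate charged ("neither" within 2 percentage points) (alder / maple / neither)
- amount of product at the end, in percent of the substrate charged, alder
- amount of product at the end, in percent of the substrate charged, maple

- steps under discussion: intermediate B <-> intermediate C; intermediate B -> product; intermediate B -> decomposed reagent; substrate -> product; substrate -> intermediate B; substrate <-> intermediate A

Divide the product by that difference. The last readings give 0.470 in the red run and 0.480 in the green run, with a mean of 0.475. Call this the product share, the fraction of reacted substrate found as product; the usual term is selectivity. Its zero of scale is the even split, 0.5, and the mean reads 0.0250 below that.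

Two chemists argue over these readings. The first says the share holds in both new flasks, so product is the share times the conversion. The second says the unseen part is a queue on its way to product, so reacted substrate ends as product. The second then expects about 77% in alder and 48% in maple, taking the forecast's conversions. The first replies that two runs with different temperatures and charges read close shares. The second points to the substrate still there at those last readings, 48.5% in the red run and 27.7% in the green run.

The forecast is the first chemist's number, with a share of 0.45 against our 0.475. It says alder, with 35% for alder and 22% for maple, on the ground of “apparently a fixed split”.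

    intermediate B ⇌ intermediate C (K = 0.470, k = 9.50 × 10⁻⁴ /s, Ea = 82.0 kJ/mol, ΔH = −34.0 kJ/mol)
    intermediate B → product (k = 9.70 × 10⁻⁴ /s, Ea = 102 kJ/mol)
    intermediate B → decomposed reagent (k = 9.60 × 10⁻⁴ /s, Ea = 101 kJ/mol)
    substrate → product (k = 2.10 × 10⁻⁴ /s, Ea = 89.0 kJ/mol)
    substrate → intermediate B (k = 2.00 × 10⁻⁴ /s, Ea = 105 kJ/mol)
    substrate ⇌ intermediate A (K = 2.80, k = 2.00 × 10⁻⁴ /s, Ea = 98.0 kJ/mol, ΔH = −34.0 kJ/mol)
    (constants at 35 °C)

Alder gives 36.9% and maple 22.0%, so alder finishes higher and the first chemist wins at these times. In alder, the share times the reacted fraction gives 35.8%. The second view comes nearer at long times, though not the whole way. Alder at 400 min holds 66.0% product with 1.42% substrate left, a share of 0.670, which is above the even split and below 1.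

Maple read at 80 min has 66% substrate left, so the share gives 16.4% product. The computed value is 15.7%.

(The numbers in the tables come from a simulation on assumed constants; noise was put on by code.)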